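**Plan**

- Retrosynthesis: after removal of three MOM ethers, ring C is cut at C2–C3 and at O1–C8a. This gives a ring B aldehyde (C2=O1) and a ring A 2-fluoroacetophenone (C3–C4(=O)–C4a–C8a–F), used as its trimethylsilyl enol ether.
- Enabling feature: in the phloroglucinol ring A, C8a is ortho to the C4 carbonyl and meta to both O5 and O7. A fluorine on C8a is therefore an SNAr-active leaving group that no ring oxygen deactivates, while the same carbonyl makes C3 a nucleophile. The four-atom unit C3–C4–C4a–C8a can thus add across C2=O1 in a formal [4+2] annulation.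
- Forward, ring A fragment: 5-fluororesorcinol is acetylated, di-iodinated, MOM-protected, doubly prenylated by Stille coupling and converted into the enol silane. Ring B fragment: 3-bromo-4,5-dihydroxybenzaldehyde is 4-O-methylated, MOM-protected and prenylated by Stille coupling.
- Union: a catalytic enantioselective Mukaiyama aldol is followed in the same flask by a fluoride-relayed SNAr that closes ring C. The two helpers, Me3Si on O4 and F on C8a, leave together as Me3SiF. Acid then removes the MOM groups.
- Stereochemistry: the only stereocentre, C2 (S), is set by the chiral boron Lewis acid in the aldol stage (Si-face attack on the aldehyde). It is kept because the O1–C2 bond is never broken and ring C is not closed by a reversible oxa-Michael addition.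

Key step: step 9

Assumption: the L-tryptophan-derived oxazaborolidinone is taken to direct enol silanes to the Re face of aryl aldehydes, so the D-tryptophan-derived antipode is specified for Si-face attack; the antipode would be used if a model aldol showed the opposite sense.

**Route**

Step 1
Reactants: 1 5-fluorobenzene-1,3-diol (5-fluororesorcinol)
Product: 2 1-(2-fluoro-4,6-dihydroxyphenyl)ethan-1-one
Conditions: AcOH, ZnCl2, 130 °C
Reagents that add atoms: acetic acid, CC(=O)O
Why: Nencki acylation (Friedel–Crafts type) of a resorcinol should go to C4, para to one hydroxyl and ortho to the other as with resorcinol and orcinol, which here is the carbon next to fluorine.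

Step 2
Reactants: 2 1-(2-fluoro-4,6-dihydroxyphenyl)ethan-1-one
Product: 3 1-(2-fluoro-4,6-dihydroxy-3,5-diiodophenyl)ethan-1-one
Conditions: NIS (2.1 equiv), DMF, 0 °C to rt
Reagents that add atoms: N-iodosuccinimide, O=C1CCC(=O)N1I
Why: Electrophilic aromatic iodination should take both remaining ring positions, each of which is ortho or para to both hydroxyl groups, and so turn them into handles for carbon–carbon coupling.

Step 3
Reactants: 3 1-(2-fluoro-4,6-dihydroxy-3,5-diiodophenyl)ethan-1-one
Product: 4 1-[2-fluoro-3,5-diiodo-4,6-bis(methoxymethoxy)phenyl]ethan-1-one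
Conditions: NaH, MOMCl, DMF, 0 °C to rt
Reagents that add atoms: chloromethyl methyl ether, COCCl
Why: Williamson-type O-alkylation of both sodium phenoxides, the hydrogen-bonded one included, should give the bis-MOM ether that masks the acidic phenols for the enolate, coupling and SNAr chemistry to come.

Step 4
Reactants: 4 1-[2-fluoro-3,5-diiodo-4,6-bis(methoxymethoxy)phenyl]ethan-1-one
Product: 5 1-[2-fluoro-4,6-bis(methoxymethoxy)-3,5-bis(3-methylbut-2-en-1-yl)phenyl]ethan-1-one
Conditions: Bu3SnCH2CH=CMe2 (2.6 equiv), Pd(PPh3)4 (10 mol %), DMF, 90 °C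
Reagents that add atoms: tributyl(3-methylbut-2-en-1-yl)stannane, CC(C)=CC[Sn](CCCC)(CCCC)CCCC
Why: A twofold Stille coupling at the two C–I bonds should transfer the prenyl group with its linear connectivity while the C–F bond and the ketone stay untouched.

Step 5
Reactants: 5 1-[2-fluoro-4,6-bis(methoxymethoxy)-3,5-bis(3-methylbut-2-en-1-yl)phenyl]ethan-1-one
Product: 6 {1-[2-fluoro-4,6-bis(methoxymethoxy)-3,5-bis(3-methylbut-2-en-1-yl)phenyl]ethenyl}oxy(trimethyl)silane
Conditions: LiN(SiMe3)2, Me3SiCl, THF, −78 °C
Reagents that add atoms: chlorotrimethylsilane, C[Si](C)(C)Cl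
Why: Kinetic deprotonation of the only enolisable position, the acetyl methyl group, and O-silylation of the lithium enolate should give the enol silane (silyl enol ether formation).

Step 6
Reactants: 7 3-bromo-4,5-dihydroxybenzaldehyde
Product: 8 3-bromo-5-hydroxy-4-methoxybenzaldehyde
Conditions: MeI (1.05 equiv), Li2CO3, DMF, 40 °C
Reagents that add atoms: iodomethane, CI
Why: The 4-hydroxyl, para to the formyl group and ortho to bromine, is the more acidic one, so the weak base should form only its phenoxide and the Williamson methylation should be selective for O4, as in the 4-O-alkylation of protocatechualdehydes.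

Step 7
Reactants: 8 3-bromo-5-hydroxy-4-methoxybenzaldehyde
Product: 9 3-bromo-4-methoxy-5-(methoxymethoxy)benzaldehyde
Conditions: MOMCl, i-Pr2NEt, CH2Cl2, 0 °C to rt
Reagents that add atoms: chloromethyl methyl ether, COCCl
Why: O-Alkylation of the remaining phenol under amine base should give the MOM ether, which matches the ring A protecting groups so that one acid step frees all three phenols at the end.

Step 8
Reactants: 9 3-bromo-4-methoxy-5-(methoxymethoxy)benzaldehyde
Product: 10 4-methoxy-3-(methoxymethoxy)-5-(3-methylbut-2-en-1-yl)benzaldehyde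
Conditions: Bu3SnCH2CH=CMe2 (1.3 equiv), Pd(PPh3)4 (5 mol %), DMF, 90 °C
Reagents that add atoms: tributyl(3-methylbut-2-en-1-yl)stannane, CC(C)=CC[Sn](CCCC)(CCCC)CCCC
Why: Stille coupling of the aryl bromide should install the linear prenyl group and tolerates the free aldehyde, which organomagnesium or organolithium prenylation would not.

Step 9
Reactants: 6 {1-[2-fluoro-4,6-bis(methoxymethoxy)-3,5-bis(3-methylbut-2-en-1-yl)phenyl]ethenyl}oxy(trimethyl)silane (limiting); 10 4-methoxy-3-(methoxymethoxy)-5-(3-methylbut-2-en-1-yl)benzaldehyde (1.1 equiv)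
Product: 13 (2S)-5,7-bis(methoxymethoxy)-2-[4-methoxy-3-(methoxymethoxy)-5-(3-methylbut-2-en-1-yl)phenyl]-6,8-bis(3-methylbut-2-en-1-yl)-2,3-dihydro-4H-chromen-4-one, via silyl ether 11 (not isolated), via ammonium alkoxide 12 (not isolated)
Conditions: (R)-2-butyl-4-(indol-3-ylmethyl)-3-tosyl-1,3,2-oxazaborolidin-5-one (20 mol %), EtCN, −78 °C; then Bu4N[Ph3SiF2] (0.5 equiv), THF, −78 to −20 °C; pH 7 buffer
Reagents that add atoms: none
Why: Proposed new method: C3 of enol silane 6 attacks the Si face of the boron-bound aldehyde 10 (Mukaiyama aldol with silyl transfer, C2–C3 bond) to give 11, and fluoride then unmasks alkoxide 12, whose O1 adds to C8a and expels fluoride through a Meisenheimer complex (SNAr, O1–C8a bond), the expelled fluoride desilylating the next molecule of 11 so that silicon and fluorine leave together as Me3SiF. The closest known reaction types are the oxazaborolidinone-catalysed Mukaiyama aldol of aryl methyl ketone enol silanes with aryl aldehydes and the fluoride-catalysed SNAr etherification of aryl fluorides by silyl ethers, and their union into a formal [4+2] annulation on an ortho-fluoroaryl ketone is the untested part. Ring C closes in a six-membered addition–elimination by ipso attack of O1 at C8a (6-exo-trig with respect to the C8=C8a bond of the arene). The only new stereocentre, C2, is fixed by the chiral catalyst in the aldol stage, where the indole of the tryptophan unit shields the Re face of the coordinated aldehyde, and it is not touched in the ring closure because the C2–O1 bond is never broken. The step needs ring closure to outrun retro-aldol cleavage and E1cB dehydration of 12 and needs attack at C8a only, which the substrate secures because C8a is ortho to the C4 carbonyl and meta to both O5 and O7, because fluoride is the best SNAr leaving group, and because the MOM ethers keep any phenoxide from deactivating ring A. Keeping 6 as the limiting reagent leaves no enol silane to be turned into free enolate in the fluoride stage, and the low standing concentration of 12 in the relay suppresses bimolecular base chemistry such as deprotonation of 13 at C3.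

Step 10
Reactants: 13 (2S)-5,7-bis(methoxymethoxy)-2-[4-methoxy-3-(methoxymethoxy)-5-(3-methylbut-2-en-1-yl)phenyl]-6,8-bis(3-methylbut-2-en-1-yl)-2,3-dihydro-4H-chromen-4-one
Product: 14 isoamoritin, (2S)-5,7-dihydroxy-2-[3-hydroxy-4-methoxy-5-(3-methylbut-2-en-1-yl)phenyl]-6,8-bis(3-methylbut-2-en-1-yl)-2,3-dihydro-4H-chromen-4-one
Conditions: HCl (3 M aq), MeOH, 40 °C
Reagents that add atoms: none
Why: Acid-catalysed acetal exchange with methanol (MOM cleavage) should free the three phenols, and neither O1–C2 nor C2–C3 is labile under mild acid, so the C2 configuration should be kept.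

**Compound list**

1 | 5-fluorobenzene-1,3-diol (5-fluororesorcinol) | Oc1cc(O)cc(F)c1 | starting material
2 | 1-(2-fluoro-4,6-dihydroxyphenyl)ethan-1-one | CC(=O)c1c(O)cc(O)cc1F | intermediate
3 | 1-(2-fluoro-4,6-dihydroxy-3,5-diiodophenyl)ethan-1-one | CC(=O)c1c(O)c(I)c(O)c(I)c1F | intermediate
4 | 1-[2-fluoro-3,5-diiodo-4,6-bis(methoxymethoxy)phenyl]ethan-1-one | CC(=O)c1c(OCOC)c(I)c(OCOC)c(I)c1F | intermediate
5 | 1-[2-fluoro-4,6-bis(methoxymethoxy)-3,5-bis(3-methylbut-2-en-1-yl)phenyl]ethan-1-one | CC(=O)c1c(OCOC)c(CC=C(C)C)c(OCOC)c(CC=C(C)C)c1F | intermediate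
6 | {1-[2-fluoro-4,6-bis(methoxymethoxy)-3,5-bis(3-methylbut-2-en-1-yl)phenyl]ethenyl}oxy(trimethyl)silane | C=C(O[Si](C)(C)C)c1c(OCOC)c(CC=C(C)C)c(OCOC)c(CC=C(C)C)c1F | intermediate
7 | 3-bromo-4,5-dihydroxybenzaldehyde | O=Cc1cc(O)c(O)c(Br)c1 | starting material
8 | 3-bromo-5-hydroxy-4-methoxybenzaldehyde | O=Cc1cc(O)c(OC)c(Br)c1 | intermediate
9 | 3-bromo-4-methoxy-5-(methoxymethoxy)benzaldehyde | O=Cc1cc(OCOC)c(OC)c(Br)c1 | intermediate
10 | 4-methoxy-3-(methoxymethoxy)-5-(3-methylbut-2-en-1-yl)benzaldehyde | O=Cc1cc(OCOC)c(OC)c(CC=C(C)C)c1 | intermediate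
11 | (3S)-1-[2-fluoro-4,6-bis(methoxymethoxy)-3,5-bis(3-methylbut-2-en-1-yl)phenyl]-3-[4-methoxy-3-(methoxymethoxy)-5-(3-methylbut-2-en-1-yl)phenyl]-3-(trimethylsilyloxy)propan-1-one | COCOc1cc([C@@H](O[Si](C)(C)C)CC(=O)c2c(OCOC)c(CC=C(C)C)c(OCOC)c(CC=C(C)C)c2F)cc(CC=C(C)C)c1OC | intermediate
12 | tetrabutylammonium alkoxide of the (3S)-3-hydroxy ketone that corresponds to 11 (O–SiMe3 replaced by O−) | COCOc1cc([C@@H]([O-])CC(=O)c2c(OCOC)c(CC=C(C)C)c(OCOC)c(CC=C(C)C)c2F)cc(CC=C(C)C)c1OC.CCCC[N+](CCCC)(CCCC)CCCC | intermediate
13 | (2S)-5,7-bis(methoxymethoxy)-2-[4-methoxy-3-(methoxymethoxy)-5-(3-methylbut-2-en-1-yl)phenyl]-6,8-bis(3-methylbut-2-en-1-yl)-2,3-dihydro-4H-chromen-4-one | COCOc1cc([C@@H]2CC(=O)c3c(OCOC)c(CC=C(C)C)c(OCOC)c(CC=C(C)C)c3O2)cc(CC=C(C)C)c1OC | intermediate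
14 | isoamoritin, (2S)-5,7-dihydroxy-2-[3-hydroxy-4-methoxy-5-(3-methylbut-2-en-1-yl)phenyl]-6,8-bis(3-methylbut-2-en-1-yl)-2,3-dihydro-4H-chromen-4-one | COc1c(O)cc([C@@H]2CC(=O)c3c(O)c(CC=C(C)C)c(O)c(CC=C(C)C)c3O2)cc1CC=C(C)C | target

**Count and risks**

Total steps: 10. Longest linear sequence: 7 steps (steps 1, 2, 3, 4, 5, 9 and 10).

Steps most likely to fail:

Step 9 (Proposed new method). The liberated alkoxide may undergo retro-aldol cleavage or E1cB dehydration faster than it closes the ring, and re-addition of the fragments would erode the enantiomeric purity. The MOM ethers may also sequester the boron catalyst and slow the aldol stage. The fallback sets out from 6 and 10 and separates the two events with known chemistry. A Mukaiyama aldol under SiCl4 with a chiral bisphosphoramide Lewis base derived from 1,1'-binaphthyl-2,2'-diamine (the enantiomer that delivers Si-face addition, catalytic i-Pr2NEt, CH2Cl2, −78 °C, aqueous KF/NaHCO3 work-up) should give the isolated and purified β-hydroxy ketone (3S)-1-[2-fluoro-4,6-bis(methoxymethoxy)-3,5-bis(3-methylbut-2-en-1-yl)phenyl]-3-hydroxy-3-[4-methoxy-3-(methoxymethoxy)-5-(3-methylbut-2-en-1-yl)phenyl]propan-1-one F1. Its potassium alkoxide (KN(SiMe3)2, 18-crown-6, THF, −78 to −20 °C) should then close ring C by a classical intramolecular SNAr on the ortho-fluoroaryl ketone. The fallback comes back to the route at 13.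

Step 4. The second coupling at an iodine flanked by two ortho substituents may stall, protodeiodination may compete, and allyl transposition on palladium may give the branched 1,1-dimethylallyl isomer. The fallback sets out from 2 and avoids the halides altogether. Direct base-mediated C-prenylation of the free resorcinol (prenyl bromide, aqueous KOH, 0 °C), the classical way to 3,5-diprenylated hydroxyacetophenones, should give 1-[2-fluoro-4,6-dihydroxy-3,5-bis(3-methylbut-2-en-1-yl)phenyl]ethan-1-one F2, which is separated from mono- and O-alkylated material. Protection with NaH and MOMCl in DMF then brings the fallback back to the route at 5.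

Step 10. Protic acid may add a freed 5- or 7-hydroxyl across the neighbouring prenyl double bond (2,2-dimethylchroman formation) or hydrate a prenyl group. The fallback sets out from 13 and removes the MOM groups without protic acid. Me3SiOTf with 2,2'-bipyridyl in CH2Cl2 at 0 °C should exchange each aryl MOM ether for an aryl trimethylsilyl ether and give (2S)-2-[4-methoxy-5-(3-methylbut-2-en-1-yl)-3-(trimethylsilyloxy)phenyl]-6,8-bis(3-methylbut-2-en-1-yl)-5,7-bis(trimethylsilyloxy)-2,3-dihydro-4H-chromen-4-one F3. Addition of water and methanol at rt hydrolyses the silyl ethers, and the fallback comes back to the route at 14.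

**Further compounds**

F1 | step 9 | (3S)-1-[2-fluoro-4,6-bis(methoxymethoxy)-3,5-bis(3-methylbut-2-en-1-yl)phenyl]-3-hydroxy-3-[4-methoxy-3-(methoxymethoxy)-5-(3-methylbut-2-en-1-yl)phenyl]propan-1-one | COCOc1cc([C@@H](O)CC(=O)c2c(OCOC)c(CC=C(C)C)c(OCOC)c(CC=C(C)C)c2F)cc(CC=C(C)C)c1OC
F2 | step 4 | 1-[2-fluoro-4,6-dihydroxy-3,5-bis(3-methylbut-2-en-1-yl)phenyl]ethan-1-one | CC(=O)c1c(O)c(CC=C(C)C)c(O)c(CC=C(C)C)c1F
F3 | step 10 | (2S)-2-[4-methoxy-5-(3-methylbut-2-en-1-yl)-3-(trimethylsilyloxy)phenyl]-6,8-bis(3-methylbut-2-en-1-yl)-5,7-bis(trimethylsilyloxy)-2,3-dihydro-4H-chromen-4-one | COc1c(O[Si](C)(C)C)cc([C@@H]2CC(=O)c3c(O[Si](C)(C)C)c(CC=C(C)C)c(O[Si](C)(C)C)c(CC=C(C)C)c3O2)cc1CC=C(C)C
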